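**Retrosynthetic overview**

1. Ring A is the resorcinol-type ring (OH, O-aryl and tether at 1,3,5), ring B is the 2,6-dihydroxy-4-alkylphenoxy ring, and the tether is numbered C1 (on C-4 of ring B) to C14 (on ring A). Robustol comes from O-demethylation and exhaustive hydrogenation of a 22-membered macrocyclic tetrayne (C1≡C2, C5≡C6–C7≡C8, C13≡C14) whose three phenols are methyl ethers.
2. The macrocyclic tetrayne comes from an Eglinton oxidative acetylide–acetylide coupling (Cu(OAc)2, pyridine) that makes the C6–C7 bond between the two terminal alkyne carbons of an open diaryl ether, a union of two carbons of the same (nucleophilic) polarity.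
3. The open bis(terminal alkyne) comes from two chemoselective Sonogashira couplings (hexa-1,5-diyne at the ring B C–I, then octa-1,7-diyne at the ring A C–Br) on an iodo/bromo diaryl ether, itself made by Chan–Lam O-arylation of 4-iodo-2,6-dimethoxyphenol with (3-bromo-5-methoxyphenyl)boronic acid.
4. Enabling feature: the tether is an unbranched, unfunctionalised (CH2)14 chain between aryl carbons of rings A and B, so every tether carbon may pass through the sp level. C6 and C7 are plain methylenes lying 6 and 8 carbons from the rings, so the two halves map onto hexa-1,5-diyne and octa-1,7-diyne, and hydrogenation later erases all eight sp carbons.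
5. Ring order: rings A and B are bought; the diaryl ether is made first (step 2) and the only ring formed in the route is the 22-membered macrocycle (step 5).

Key step: step 5

Assumption: hexa-1,5-diyne is used as its commercial solution in pentane, and both diynes are used in excess so that each is arylated at one end only.

**Route**

Step 1
Reactants: 1 2,6-dimethoxyphenol
Product: 2 4-iodo-2,6-dimethoxyphenol
Conditions: NIS (1.0 equiv), NaH (0.05 equiv), CHCl3, −45 °C to 20 °C, dark
Reagents that add atoms: N-iodosuccinimide, O=C1CCC(=O)N1I
Why: Electrophilic aromatic iodination is steered para by the phenol (phenoxide) oxygen, both ortho positions being occupied by methoxy groups, in analogy to the para bromination of the same phenol with NBS under catalytic base.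

Step 2
Reactants: 2 4-iodo-2,6-dimethoxyphenol; 3 (3-bromo-5-methoxyphenyl)boronic acid (2 equiv)
Product: 4 2-(3-bromo-5-methoxyphenoxy)-5-iodo-1,3-dimethoxybenzene
Conditions: Cu(OAc)2 (2.5 equiv), pyridine (5 equiv), 4 Å molecular sieves, CH2Cl2, 20 °C
Reagents that add atoms: none
Why: Chan–Lam coupling (aryl transfer from boron to divalent copper, phenoxide binding, oxidation to trivalent copper and C–O reductive elimination) runs at room temperature, so the C–I and C–Br bonds stay intact, and the para iodine blocks oxidative para coupling of the electron-rich phenol.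

Step 3
Reactants: 4 2-(3-bromo-5-methoxyphenoxy)-5-iodo-1,3-dimethoxybenzene; 5 hexa-1,5-diyne (6 equiv)
Product: 6 2-(3-bromo-5-methoxyphenoxy)-5-(hexa-1,5-diyn-1-yl)-1,3-dimethoxybenzene
Conditions: Pd(PPh3)2Cl2 (3 mol%), CuI (6 mol%), Et3N/THF, degassed, 20 °C
Reagents that add atoms: none
Why: Sonogashira coupling in which zerovalent palladium inserts into the aryl C–I bond at room temperature far faster than into the aryl C–Br bond, while the excess of the symmetric diyne ensures arylation at one terminus only.

Step 4
Reactants: 6 2-(3-bromo-5-methoxyphenoxy)-5-(hexa-1,5-diyn-1-yl)-1,3-dimethoxybenzene; 7 octa-1,7-diyne (15 equiv)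
Product: 8 5-(hexa-1,5-diyn-1-yl)-1,3-dimethoxy-2-[3-methoxy-5-(octa-1,7-diyn-1-yl)phenoxy]benzene
Conditions: Pd(PPh3)2Cl2 (5 mol%), CuI (10 mol%), Et3N, degassed, 70 °C, slow addition of 6
Reagents that add atoms: none
Why: Sonogashira coupling of the unhindered ring A bromide at elevated temperature, where the large excess of octa-1,7-diyne and the slow addition of 6 statistically suppress coupling through the terminal alkyne already present on the ring B arm.

Step 5
Reactants: 8 5-(hexa-1,5-diyn-1-yl)-1,3-dimethoxy-2-[3-methoxy-5-(octa-1,7-diyn-1-yl)phenoxy]benzene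
Product: 9 macrocyclic tetrayne (tri-O-methylrobustol carrying the triple bonds C1≡C2, C5≡C6, C7≡C8 and C13≡C14 in the tether; 22-membered ring with a conjugated C5–C8 diyne)
Conditions: Cu(OAc)2 (10 equiv), pyridine/MeCN (3:1), 60 °C, Ar, 8 added by syringe pump over 12 h (final 1 mM)
Reagents that add atoms: none
Why: Eglinton (Glaser-type) oxidative homocoupling: pyridine-assisted cupration of the two terminal C–H alkynes gives copper acetylides, which combine within a dinuclear copper acetylide and release two monovalent copper centres as the sp–sp bond C6–C7 forms, so two carbons of the same nucleophilic polarity are united at the expense of Cu(OAc)2. The closest known reaction type is the Cu(OAc)2/pyridine cyclisation of α,ω-diynes to macrocyclic 1,3-diynes, by which rings of 16 to 30 members built from hexa-1,5-diyne and octa-1,7-diyne units are formed. The single ring closed is the 22-membered macrocycle, formed end-to-end with both carbons of the new bond inside the ring; the linear C4–C9 rod fits because the C3–C4 hinge can turn gauche, the C9–C12 segment is flexible, and the meta-substituted ring A with the ether oxygen supplies a bend of about 120 degrees. No stereocentre is created. The step needs chemoselectivity for the terminal alkynes, secured because the two aryl alkynes carry no C–H and cannot be cuprated. It also needs ring closure to beat intermolecular coupling, secured by slow addition of 8 into a large excess of Cu(OAc)2 so that its stationary concentration stays below millimolar, while the aryl methyl ethers and the diaryl ether are inert.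

Step 6
Reactants: 9 macrocyclic tetrayne
Product: 10 tri-O-methylrobustol (the saturated 22-membered macrocycle with three aryl methyl ethers)
Conditions: H2 (3 atm), Pd/C (10 wt% Pd), EtOAc/EtOH, 20 °C
Reagents that add atoms: none
Why: Heterogeneous catalytic hydrogenation should saturate all four triple bonds (eight equivalents of H2), while aryl ethers, the diaryl ether and the arenes are not reduced under these mild conditions.

Step 7
Reactants: 10 tri-O-methylrobustol
Product: 11 robustol
Conditions: BBr3 (6 equiv), CH2Cl2, −78 °C to 20 °C; then H2O, 0 °C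
Reagents that add atoms: none
Why: Lewis-acid aryl methyl ether cleavage, in which boron binds each methoxy oxygen and bromide removes the methyl group by SN2, whereas the diaryl ether offers no alkyl carbon for attack and survives.

**Compound list**

1 | 2,6-dimethoxyphenol | COc1cccc(OC)c1O | starting material
2 | 4-iodo-2,6-dimethoxyphenol | COc1cc(I)cc(OC)c1O | intermediate
3 | (3-bromo-5-methoxyphenyl)boronic acid | COc1cc(Br)cc(c1)B(O)O | starting material
4 | 2-(3-bromo-5-methoxyphenoxy)-5-iodo-1,3-dimethoxybenzene | COc1cc(Br)cc(c1)Oc1c(OC)cc(I)cc1OC | intermediate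
5 | hexa-1,5-diyne | C#CCCC#C | starting material
6 | 2-(3-bromo-5-methoxyphenoxy)-5-(hexa-1,5-diyn-1-yl)-1,3-dimethoxybenzene | COc1cc(Br)cc(c1)Oc1c(OC)cc(cc1OC)C#CCCC#C | intermediate
7 | octa-1,7-diyne | C#CCCCCC#C | starting material
8 | 5-(hexa-1,5-diyn-1-yl)-1,3-dimethoxy-2-[3-methoxy-5-(octa-1,7-diyn-1-yl)phenoxy]benzene | COc1cc(cc(c1)Oc1c(OC)cc(cc1OC)C#CCCC#C)C#CCCCCC#C | intermediate
9 | macrocyclic tetrayne (tri-O-methylrobustol with C1≡C2, C5≡C6, C7≡C8 and C13≡C14 triple bonds) | COc1cc2cc(c1)Oc1c(OC)cc(cc1OC)C#CCCC#CC#CCCCCC#C2 | intermediate
10 | tri-O-methylrobustol | COc1cc2cc(c1)Oc1c(OC)cc(cc1OC)CCCCCCCCCCCCCC2 | intermediate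
11 | robustol | Oc1cc2cc(c1)Oc1c(O)cc(cc1O)CCCCCCCCCCCCCC2 | target

**Totals**

Total step count: 7. Longest linear sequence: 7 steps (1 to 11).

**Steps most likely to fail**

Step 5. Intermolecular acetylide coupling may outrun ring closure, because the rigid aryl-alkyne arms disfavour the folded conformer and give linear and cyclic oligomers. The fallback makes the C6–C7 bond intermolecularly and closes the ring by palladium catalysis instead. It sets out from 6, whose terminal alkyne should be brominated (NBS, AgNO3 cat., acetone) to the bromoalkyne 2-(3-bromo-5-methoxyphenoxy)-5-(6-bromohexa-1,5-diyn-1-yl)-1,3-dimethoxybenzene F1. Cadiot–Chodkiewicz coupling of F1 with excess 7 (CuCl cat., NH2OH·HCl, n-BuNH2, THF/H2O, 0 °C) should give 2-(3-bromo-5-methoxyphenoxy)-1,3-dimethoxy-5-(tetradeca-1,5,7,13-tetrayn-1-yl)benzene F2. An intramolecular Sonogashira macrocyclisation of F2 at high dilution (Pd(PPh3)4, CuI, Et3N, toluene, 80 °C, slow addition) then joins C14 to ring A and comes back to the route at 9.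

Step 2. Oxidative self-coupling of the electron-rich, doubly ortho-substituted phenol under divalent copper, together with protodeboronation of the boronic acid, may outpace the slow O-arylation. The fallback is a metal-free arylation with a diaryliodonium salt. Commercial 1-bromo-3-iodo-5-methoxybenzene (COc1cc(Br)cc(I)c1) should be oxidised with mCPBA and TsOH·H2O and trapped with 1,3,5-trimethoxybenzene to give (3-bromo-5-methoxyphenyl)(2,4,6-trimethoxyphenyl)iodonium 4-methylbenzenesulfonate F3. The fallback sets out from 2, which with t-BuOK and F3 in THF/toluene at 20 °C should accept the bromo-methoxyphenyl group (the trimethoxyphenyl group serves as the non-transferred ligand), and it comes back to the route at 4.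

Step 4. The terminal alkyne already present on the ring B arm may compete with octa-1,7-diyne for the arylpalladium intermediate, and copper-mediated alkyne homocoupling may add to the loss, giving oligomers. The fallback caps that alkyne temporarily. It sets out from 6, which with EtMgBr in THF and then TMSCl should give {6-[4-(3-bromo-5-methoxyphenoxy)-3,5-dimethoxyphenyl]hexa-1,5-diyn-1-yl}trimethylsilane F4. Sonogashira coupling of F4 with 7 (Pd(PPh3)2Cl2, CuI, Et3N, 70 °C) should give {6-[3,5-dimethoxy-4-[3-methoxy-5-(octa-1,7-diyn-1-yl)phenoxy]phenyl]hexa-1,5-diyn-1-yl}trimethylsilane F5. Desilylation of F5 (K2CO3, MeOH, 20 °C) comes back to the route at 8.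

**Further compounds**

F1 | step 5 | 2-(3-bromo-5-methoxyphenoxy)-5-(6-bromohexa-1,5-diyn-1-yl)-1,3-dimethoxybenzene | COc1cc(Br)cc(c1)Oc1c(OC)cc(cc1OC)C#CCCC#CBr
F2 | step 5 | 2-(3-bromo-5-methoxyphenoxy)-1,3-dimethoxy-5-(tetradeca-1,5,7,13-tetrayn-1-yl)benzene | COc1cc(Br)cc(c1)Oc1c(OC)cc(cc1OC)C#CCCC#CC#CCCCCC#C
F3 | step 2 | (3-bromo-5-methoxyphenyl)(2,4,6-trimethoxyphenyl)iodonium 4-methylbenzenesulfonate | COc1cc(Br)cc(c1)[I+]c1c(OC)cc(OC)cc1OC.Cc1ccc(cc1)S(=O)(=O)[O-]
F4 | step 4 | {6-[4-(3-bromo-5-methoxyphenoxy)-3,5-dimethoxyphenyl]hexa-1,5-diyn-1-yl}trimethylsilane | COc1cc(Br)cc(c1)Oc1c(OC)cc(cc1OC)C#CCCC#C[Si](C)(C)C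
F5 | step 4 | {6-[3,5-dimethoxy-4-[3-methoxy-5-(octa-1,7-diyn-1-yl)phenoxy]phenyl]hexa-1,5-diyn-1-yl}trimethylsilane | COc1cc(cc(c1)Oc1c(OC)cc(cc1OC)C#CCCC#C[Si](C)(C)C)C#CCCCCC#C
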